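## Retrosynthetic overview

1. The target 21 comes from alkyne 20 by ethylene enyne metathesis, so the acid-sensitive dienol is made last; the 6-OAc/18-OH pattern is set on alkyne triol 17 (silylate O-18, acetylate O-6, desilylate).
2. Alkyne 17 comes from δ-lactone 15 (half-reduction, Ohira–Bestmann); the lactone masks O-8 and supplies C-13.
3. Key step: the C-6–O bond is made by a C-18-hydroxyl-directed δ-C–H hydroxylation of lactone 13 (proposed new reaction).
4. Lactone 13 comes from acyclic (S)-epoxy ester 12 in one epoxide-opening cascade: ring A, then ring B, then C-8–O lactone closure. The epoxide oxygen becomes 18-OH and the Z alkene puts the C-9 chain axial.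
5. Epoxide 12 comes from nerol, tert-butyl acetate and a bromo ketal by chain assembly and asymmetric Corey–Chaykovsky epoxidation.

Assumption: the SMILES is read literally as (4S,5S,6R,8S,9R,10R) in labdane numbering (used from 13 on): a trans-decalin with the 4-, 8- and 10-methyl groups on one face and H-5, C-18, O-6, O-8 and the C-9 chain on the other.
Assumption: in step 6 the (S)-binaphthoxide catalyst is taken to give the (S)-epoxide; if the sense is opposite, the (R)-catalyst is used.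

## Route

Step 1
Reactants: 1 nerol [(2Z)-3,7-dimethylocta-2,6-dien-1-ol]
Product: 2 neryl bromide [(2Z)-1-bromo-3,7-dimethylocta-2,6-diene]
Conditions: PBr3 (0.4 equiv), Et2O, −20 → 0 °C
Reagents that add atoms: phosphorus tribromide, BrP(Br)Br
Why: PBr3 bromination of a primary allylic alcohol (SN2 on the bromophosphite) at low temperature keeps the Z double bond and avoids allylic transposition.

Step 2
Reactants: 2 neryl bromide; 3 tert-butyl acetate
Product: 5 tert-butyl (4Z)-5,9-dimethyldeca-4,8-dienoate, via lithium enolate 4 (not isolated)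
Conditions: LiN(iPr)2, THF, −78 °C; then 2, DMPU, −78 → 0 °C
Reagents that add atoms: none
Why: Ester enolate alkylation, an SN2 attack on the primary allylic bromide, adds C-12 and C-13 with the ester that later closes the lactone and leaves the Z alkene untouched.

Step 3
Reactants: 5 tert-butyl (4Z)-5,9-dimethyldeca-4,8-dienoate
Product: 6 tert-butyl (4Z,8E)-10-hydroxy-5,9-dimethyldeca-4,8-dienoate
Conditions: SeO2 (0.1 equiv), tBuOOH (3 equiv), salicylic acid (0.1 equiv), CH2Cl2, 20 °C
Reagents that add atoms: tert-butyl hydroperoxide, CC(C)(C)OO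
Why: SeO2-catalysed allylic oxidation (ene reaction, then [2,3]-sigmatropic shift) attacks the more reactive terminal isopropylidene at its E methyl group, so the new CH2OH is E.

Step 4
Reactants: 6 tert-butyl (4Z,8E)-10-hydroxy-5,9-dimethyldeca-4,8-dienoate
Product: 7 tert-butyl (4Z,8E)-10-bromo-5,9-dimethyldeca-4,8-dienoate
Conditions: CBr4, PPh3, CH2Cl2, 0 °C
Reagents that add atoms: carbon tetrabromide, BrC(Br)(Br)Br
Why: Appel reaction, SN2 displacement on the alkoxyphosphonium salt at the primary allylic carbon, gives the bromide without moving either double bond.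

Step 5
Reactants: 7 tert-butyl (4Z,8E)-10-bromo-5,9-dimethyldeca-4,8-dienoate; 8 2-(2-bromoethyl)-2-methyl-1,3-dioxolane
Product: 11 tert-butyl (4Z,8E)-5,9-dimethyl-13-oxotetradeca-4,8-dienoate, via Grignard reagent 9 (not isolated), via dioxolane ketal 10 (not isolated)
Conditions: 8, Mg, THF, 25 °C; then 7, Li2CuCl4 (3 mol %), THF, −40 → 0 °C; then 1 M HCl, acetone, 20 °C
Reagents that add atoms: magnesium, [Mg] (stays in 9 only); water, O
Why: Copper-catalysed Grignard–allylic bromide coupling (SN2 at the CH2Br carbon) joins C-1 to C-2 without touching the tert-butyl ester at low temperature, and dilute acid then hydrolyses only the dioxolane.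

Step 6
Reactants: 11 tert-butyl (4Z,8E)-5,9-dimethyl-13-oxotetradeca-4,8-dienoate
Product: 12 tert-butyl (4Z,8E)-5,9-dimethyl-12-[(2S)-2-methyloxiran-2-yl]dodeca-4,8-dienoate
Conditions: Me3S(O)I, NaH, THF, 20 °C (ylide preformed); then 11, LaLi3[(S)-binaphthoxide]3 (5 mol %), (2,4,6-(MeO)3C6H2)3P=O (5 mol %), 5 Å MS, THF, 20 °C
Reagents that add atoms: trimethylsulfoxonium iodide, C[S+](C)(C)=O.[I-]
Why: Catalytic asymmetric Corey–Chaykovsky epoxidation of a methyl ketone, in which the lanthanum–lithium binaphthoxide binds ketone and sulfoxonium ylide and delivers CH2 to one ketone face, fixes the future C-4 as the (S)-epoxide while ester and alkenes are inert.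

Step 7
Reactants: 12 tert-butyl (4Z,8E)-5,9-dimethyl-12-[(2S)-2-methyloxiran-2-yl]dodeca-4,8-dienoate
Product: 13 (4S,5S,8S,9R,10R)-18-hydroxy-14,15,16-trinorlabdano-13,8-lactone
Conditions: MeAlCl2 (1.5 equiv), CH2Cl2, −78 °C; aq. KNaC4H4O6
Reagents that add atoms: none
Why: Epoxide-initiated cation–olefin bicyclisation through a chair–chair fold: backside attack of the E alkene on the activated tertiary epoxide carbon inverts C-4 with the CH2O–Al arm equatorial, anti addition across the E alkene gives the trans ring fusion (C-5, C-10), anti addition across the Z alkene puts the C-9 chain axial, and the ester carbonyl oxygen closes the C-8–O bond on the face of that chain with loss of isobutene to give the cis-fused δ-lactone.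

Step 8
Reactants: 13 (4S,5S,8S,9R,10R)-18-hydroxy-14,15,16-trinorlabdano-13,8-lactone
Product: 15 (4S,5S,6R,8S,9R,10R)-6,18-dihydroxy-14,15,16-trinorlabdano-13,8-lactone, via 6-hydroperoxide 14 (not isolated)
Conditions: (Bu4N)2CeCl6 (10 mol %), O2 (1 atm), 400 nm LEDs, MeCN, 20 °C; then PPh3, 0 °C
Reagents that add atoms: dioxygen, O=O
Why: Proposed new method: free-alcohol-directed aerobic δ-C(sp3)–H hydroxylation, in which the tetravalent cerium alkoxide of the C-18 hydroxyl undergoes LMCT homolysis to the alkoxy radical, which sits in a syn-pentane contact with the equatorial H-6 and removes it by 1,5-hydrogen transfer (C-2 is anti and O-8 is masked in the lactone), the C-6 radical is trapped by O2 on its open equatorial face because the axial face is blocked by the 8- and 10-methyl groups, the peroxyl radical reoxidises trivalent cerium and PPh3 reduces the hydroperoxide to the 6-alcohol with the target configuration; the closest known reaction types are cerium-LMCT δ-C–H amination of alkanols, the Barton nitrite photolysis under oxygen and the hypoiodite δ-functionalisation of alcohols.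

Step 9
Reactants: 15 (4S,5S,6R,8S,9R,10R)-6,18-dihydroxy-14,15,16-trinorlabdano-13,8-lactone
Product: 16 (4S,5S,6R,8S,9R,10R)-8,13-epoxy-14,15,16-trinorlabdane-6,13,18-triol (lactol; both C-13 epimers)
Conditions: iBu2AlH (4 equiv), CH2Cl2, −78 °C; aq. KNaC4H4O6
Reagents that add atoms: none
Why: Half-reduction of a lactone with iBu2AlH stops at the aluminium hemiacetal at −78 °C and gives the lactol on work-up, the two free hydroxyls only consuming hydride.

Step 10
Reactants: 16 (4S,5S,6R,8S,9R,10R)-8,13-epoxy-14,15,16-trinorlabdane-6,13,18-triol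
Product: 17 (4S,5S,6R,8S,9R,10R)-15,16-dinorlabd-13-yne-6,8,18-triol
Conditions: MeC(O)C(N2)P(O)(OMe)2, K2CO3, MeOH, 0 → 20 °C
Reagents that add atoms: dimethyl (1-diazo-2-oxopropyl)phosphonate, CC(=O)C(=[N+]=[N-])P(=O)(OC)OC
Why: Ohira–Bestmann (Seyferth–Gilbert) homologation converts the open hydroxy-aldehyde form of the lactol into the terminal alkyne and sets the C-8 hydroxyl free without touching a stereocentre.

Step 11
Reactants: 17 (4S,5S,6R,8S,9R,10R)-15,16-dinorlabd-13-yne-6,8,18-triol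
Product: 19 (4S,5S,6R,8S,9R,10R)-18-(tert-butyldimethylsilyloxy)-8-hydroxy-15,16-dinorlabd-13-yn-6-yl acetate, via silyl ether 18 (not isolated)
Conditions: TBSCl (1.05 equiv), imidazole, CH2Cl2, 0 °C; then Ac2O, DMAP, pyridine, 20 °C
Reagents that add atoms: tert-butyldimethylsilyl chloride, CC(C)(C)[Si](C)(C)Cl; acetic anhydride, CC(=O)OC(C)=O
Why: Sequential silylation and acetylation: TBSCl takes only the primary C-18 hydroxyl, DMAP-catalysed acetylation then takes the secondary C-6 hydroxyl, and the tertiary C-8 hydroxyl is too hindered to react.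

Step 12
Reactants: 19 (4S,5S,6R,8S,9R,10R)-18-(tert-butyldimethylsilyloxy)-8-hydroxy-15,16-dinorlabd-13-yn-6-yl acetate
Product: 20 (4S,5S,6R,8S,9R,10R)-8,18-dihydroxy-15,16-dinorlabd-13-yn-6-yl acetate
Conditions: HF·pyridine, pyridine, THF, 0 → 20 °C
Reagents that add atoms: none
Why: Fluoride desilylation under buffered, non-basic conditions removes the silyl ether without the base that would let the acetyl group migrate from O-6 to the neighbouring O-18.

Step 13
Reactants: 20 (4S,5S,6R,8S,9R,10R)-8,18-dihydroxy-15,16-dinorlabd-13-yn-6-yl acetate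
Product: 21 (4S,5S,6R,8S,9R,10R)-8,18-dihydroxylabda-13(16),14-dien-6-yl acetate (target, CNP0312185.2)
Conditions: ethylene (4 bar), second-generation Grubbs catalyst RuCl2(=CHPh)(PCy3)(H2IMes) (5 mol %), CH2Cl2, 40 °C
Reagents that add atoms: ethylene, C=C
Why: Enyne cross-metathesis of the terminal alkyne with ethylene gives the 2-substituted buta-1,3-diene directly under neutral conditions, so the acid-sensitive dienol and the hydroxy acetate meet no acid or base afterwards.

## Compound list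

1 | nerol [(2Z)-3,7-dimethylocta-2,6-dien-1-ol] | CC(C)=CCC/C(C)=C\CO | starting material
2 | neryl bromide [(2Z)-1-bromo-3,7-dimethylocta-2,6-diene] | CC(C)=CCC/C(C)=C\CBr | intermediate
3 | tert-butyl acetate | CC(=O)OC(C)(C)C | starting material
4 | lithium enolate of tert-butyl acetate (not isolated) | C=C(O[Li])OC(C)(C)C | intermediate
5 | tert-butyl (4Z)-5,9-dimethyldeca-4,8-dienoate | CC(C)=CCC/C(C)=C\CCC(=O)OC(C)(C)C | intermediate
6 | tert-butyl (4Z,8E)-10-hydroxy-5,9-dimethyldeca-4,8-dienoate | OC/C(C)=C/CC/C(C)=C\CCC(=O)OC(C)(C)C | intermediate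
7 | tert-butyl (4Z,8E)-10-bromo-5,9-dimethyldeca-4,8-dienoate | BrC/C(C)=C/CC/C(C)=C\CCC(=O)OC(C)(C)C | intermediate
8 | 2-(2-bromoethyl)-2-methyl-1,3-dioxolane | CC1(CCBr)OCCO1 | starting material
9 | [2-(2-methyl-1,3-dioxolan-2-yl)ethyl]magnesium bromide (not isolated) | CC1(CC[Mg]Br)OCCO1 | intermediate
10 | tert-butyl (4Z,8E)-5,9-dimethyl-12-(2-methyl-1,3-dioxolan-2-yl)dodeca-4,8-dienoate (not isolated) | CC1(CCC/C(C)=C/CC/C(C)=C\CCC(=O)OC(C)(C)C)OCCO1 | intermediate
11 | tert-butyl (4Z,8E)-5,9-dimethyl-13-oxotetradeca-4,8-dienoate | CC(=O)CCC/C(C)=C/CC/C(C)=C\CCC(=O)OC(C)(C)C | intermediate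
12 | tert-butyl (4Z,8E)-5,9-dimethyl-12-[(2S)-2-methyloxiran-2-yl]dodeca-4,8-dienoate | C[C@@]1(CO1)CCC/C(C)=C/CC/C(C)=C\CCC(=O)OC(C)(C)C | intermediate
13 | (4S,5S,8S,9R,10R)-18-hydroxy-14,15,16-trinorlabdano-13,8-lactone (cis-fused δ-lactone on a trans-decalin) | O=C1CC[C@@H]2[C@]3(C)CCC[C@](C)(CO)[C@H]3CC[C@]2(C)O1 | intermediate
14 | (4S,5S,6R,8S,9R,10R)-6-hydroperoxy-18-hydroxy-14,15,16-trinorlabdano-13,8-lactone (not isolated) | O=C1CC[C@@H]2[C@]3(C)CCC[C@](C)(CO)[C@H]3[C@H](OO)C[C@]2(C)O1 | intermediate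
15 | (4S,5S,6R,8S,9R,10R)-6,18-dihydroxy-14,15,16-trinorlabdano-13,8-lactone | O=C1CC[C@@H]2[C@]3(C)CCC[C@](C)(CO)[C@H]3[C@H](O)C[C@]2(C)O1 | intermediate
16 | (4S,5S,6R,8S,9R,10R)-8,13-epoxy-14,15,16-trinorlabdane-6,13,18-triol (lactol, C-13 epimers) | OC1CC[C@@H]2[C@]3(C)CCC[C@](C)(CO)[C@H]3[C@H](O)C[C@]2(C)O1 | intermediate
17 | (4S,5S,6R,8S,9R,10R)-15,16-dinorlabd-13-yne-6,8,18-triol | C#CCC[C@@H]1[C@]2(C)CCC[C@](C)(CO)[C@H]2[C@H](O)C[C@]1(C)O | intermediate
18 | (4S,5S,6R,8S,9R,10R)-18-(tert-butyldimethylsilyloxy)-15,16-dinorlabd-13-yne-6,8-diol (not isolated) | C#CCC[C@@H]1[C@]2(C)CCC[C@](C)(CO[Si](C)(C)C(C)(C)C)[C@H]2[C@H](O)C[C@]1(C)O | intermediate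
19 | (4S,5S,6R,8S,9R,10R)-18-(tert-butyldimethylsilyloxy)-8-hydroxy-15,16-dinorlabd-13-yn-6-yl acetate | C#CCC[C@@H]1[C@]2(C)CCC[C@](C)(CO[Si](C)(C)C(C)(C)C)[C@H]2[C@H](OC(C)=O)C[C@]1(C)O | intermediate
20 | (4S,5S,6R,8S,9R,10R)-8,18-dihydroxy-15,16-dinorlabd-13-yn-6-yl acetate | C#CCC[C@@H]1[C@]2(C)CCC[C@](C)(CO)[C@H]2[C@H](OC(C)=O)C[C@]1(C)O | intermediate
21 | (4S,5S,6R,8S,9R,10R)-8,18-dihydroxylabda-13(16),14-dien-6-yl acetate | C=CC(=C)CC[C@@H]1[C@]2(C)CCC[C@](C)(CO)[C@H]2[C@H](OC(C)=O)C[C@]1(C)O | target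

## Step count and risks

Total: 13 steps. Longest linear sequence: 13 steps (from nerol 1).

**Step 8 (proposed new δ-C–H hydroxylation).** It may fail through β-scission of the neopentyl-type alkoxy radical (loss of CH2O), chlorine-atom side abstraction, or over-oxidation to the 6-ketone. Fallback with known chemistry, from 13 back to 15: nitrosyl chloride in pyridine at −20 °C converts the C-18 hydroxyl of 13 into the nitrite ester F1. Irradiation of F1 (Hg lamp, Pyrex, benzene) under a stream of O2 is the Barton nitrite photolysis run in the presence of oxygen; the same 1,5-hydrogen shift occurs and the C-6 radical ends as the 6-nitrate ester F2 with the C-18 hydroxyl restored. Zn dust in AcOH then reduces the nitrate to the alcohol 15.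

**Step 7 (bicyclisation).** The 2,2-disubstituted epoxide may ionise before C–C bonding (loss of ee), shift a hydride to give an aldehyde, give the C-4 epimer, or fail to close the lactone. Fallback, from 7 back to 13, moves the controlling oxygen to C-3 and deletes it afterwards:
- Lithiated 3-methylbut-2-enyl phenyl sulfone (BuLi, THF, −78 °C) is alkylated by 7 to give the allyl sulfone F3.
- Na(Hg), Na2HPO4, MeOH removes the sulfonyl group to give the triene ester F4.
- SeO2/tBuOOH oxidises the terminal E methyl group to the allylic alcohol F5.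
- Sharpless epoxidation (Ti(OiPr)4, D-(−)-diethyl tartrate, tBuOOH, −20 °C) gives the (2R,3R)-epoxy alcohol F6.
- TBSCl/imidazole gives the silyl ether F7.
- MeAlCl2 at −78 °C cyclises F7, the C-3 carbinol stereocentre now relaying the chirality, to the 3-hydroxy lactone F8.
- Barton–McCombie deoxygenation: 1,1'-thiocarbonyldiimidazole gives the thiocarbonylimidazolide F9, and Bu3SnH/AIBN in toluene at 110 °C gives the silyl ether lactone F10.
- Bu4NF in THF frees the C-18 hydroxyl and gives 13.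

**Step 13 (enyne metathesis).** It may stall or give alkyne dimers on this polar substrate. Fallback, from 20 back to 21: Mo(CO)3(CNtBu)3-catalysed Markovnikov hydrostannation with Bu3SnH (THF, 55 °C) gives the 2-stannyl alkene F11, and Stille coupling of F11 with vinyl bromide (Pd(PPh3)4, DMF, 60 °C, no base) gives 21.

Further compounds

F1 | step 8 | (4S,5S,8S,9R,10R)-18-(nitrosooxy)-14,15,16-trinorlabdano-13,8-lactone | O=C1CC[C@@H]2[C@]3(C)CCC[C@](C)(CON=O)[C@H]3CC[C@]2(C)O1
F2 | step 8 | (4S,5S,6R,8S,9R,10R)-18-hydroxy-6-(nitrooxy)-14,15,16-trinorlabdano-13,8-lactone | O=C1CC[C@@H]2[C@]3(C)CCC[C@](C)(CO)[C@H]3[C@H](O[N+](=O)[O-])C[C@]2(C)O1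
F3 | step 7 | tert-butyl (4Z,8E)-5,9,13-trimethyl-11-(phenylsulfonyl)tetradeca-4,8,12-trienoate | CC(C)=CC(C/C(C)=C/CC/C(C)=C\CCC(=O)OC(C)(C)C)S(=O)(=O)c1ccccc1
F4 | step 7 | tert-butyl (4Z,8E)-5,9,13-trimethyltetradeca-4,8,12-trienoate | CC(C)=CCC/C(C)=C/CC/C(C)=C\CCC(=O)OC(C)(C)C
F5 | step 7 | tert-butyl (4Z,8E,12E)-14-hydroxy-5,9,13-trimethyltetradeca-4,8,12-trienoate | OC/C(C)=C/CC/C(C)=C/CC/C(C)=C\CCC(=O)OC(C)(C)C
F6 | step 7 | tert-butyl (4Z,8E)-11-[(2R,3R)-3-(hydroxymethyl)-3-methyloxiran-2-yl]-5,9-dimethylundeca-4,8-dienoate | OC[C@@]1(C)O[C@@H]1CC/C(C)=C/CC/C(C)=C\CCC(=O)OC(C)(C)C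
F7 | step 7 | tert-butyl (4Z,8E)-11-[(2R,3R)-3-(tert-butyldimethylsilyloxymethyl)-3-methyloxiran-2-yl]-5,9-dimethylundeca-4,8-dienoate | CC(C)(C)[Si](C)(C)OC[C@@]1(C)O[C@@H]1CC/C(C)=C/CC/C(C)=C\CCC(=O)OC(C)(C)C
F8 | step 7 | (3R,4S,5S,8S,9R,10R)-18-(tert-butyldimethylsilyloxy)-3-hydroxy-14,15,16-trinorlabdano-13,8-lactone | O=C1CC[C@@H]2[C@]3(C)CC[C@@H](O)[C@](C)(CO[Si](C)(C)C(C)(C)C)[C@H]3CC[C@]2(C)O1
F9 | step 7 | (3R,4S,5S,8S,9R,10R)-18-(tert-butyldimethylsilyloxy)-3-(imidazol-1-ylthiocarbonyloxy)-14,15,16-trinorlabdano-13,8-lactone | O=C1CC[C@@H]2[C@]3(C)CC[C@@H](OC(=S)n4ccnc4)[C@](C)(CO[Si](C)(C)C(C)(C)C)[C@H]3CC[C@]2(C)O1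
F10 | step 7 | (4S,5S,8S,9R,10R)-18-(tert-butyldimethylsilyloxy)-14,15,16-trinorlabdano-13,8-lactone | O=C1CC[C@@H]2[C@]3(C)CCC[C@](C)(CO[Si](C)(C)C(C)(C)C)[C@H]3CC[C@]2(C)O1
F11 | step 13 | (4S,5S,6R,8S,9R,10R)-8,18-dihydroxy-13-(tributylstannyl)-15,16-dinorlabd-13-en-6-yl acetate | C=C(CC[C@@H]1[C@]2(C)CCC[C@](C)(CO)[C@H]2[C@H](OC(C)=O)C[C@]1(C)O)[Sn](CCCC)(CCCC)CCCC
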